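The runs were computed for substances that don't exist; scatter was added.

The complex with three exchanged costs 3 incoming ligands per complex and the complex with one exchanged costs one, so I count the ligand charged per complex charged.

in all of them: starting complex 0.20 M
- oak: incoming ligand 0.20 M; run made earlier
- alder: incoming ligand 0.29 M; run made earlier
- maple: incoming ligand 0.45 M; run made earlier
- north: incoming ligand 0.160 M; time 4.0 h
- north-west: incoming ligand 0.500 M; time 4.0 h

- oak (time / h: complex with one exchanged / %, starting complex / %): 0.333: 25.8, 46.5; 0.667: 26.5, 38.8; 1.50: 24.1, 34.5; 4.00: 22.0, 32.6
- alder (time / h: complex with one exchanged / %, starting complex / %): 1.00: 22.7, 20.4; 2.00: 18.5, 19.2; 3.00: 18.3, 20.3; 4.00: 15.8, 17.6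
- maple (time / h: complex with one exchanged / %, starting complex / %): 1.00: 11.3, 6.8; 2.00: 7.9, 2.7; 3.00: 7.3, 3.2; 4.00: 5.9, 3.2

(scatter of a reading: 1 percentage point)

* which of these holds the largest part of the starting complex at the end of north (complex with three exchanged / complex with one exchanged / complex with two exchanged / starting complex)
* which of these holds the largest part of the starting complex at the end of north-west (complex with three exchanged / complex with one exchanged / complex with two exchanged / starting complex)
* complex with one exchanged at the end of north, in percent of the starting complex charged

- the analysis behind the earlier runs scatters by 1 percentage point, standard deviation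

*What do you carry into north?* North holds 0.800 equivalents of incoming ligand per starting complex charged. That is under the 3 a complex can take, so ligand is the limiting reagent.

*Why think the runs stall on ligand and not on time?* Oak, at 1.00 equivalents, drifts by 1.9 percentage points in starting complex between 1.50 h and 4.00 h, against a scatter of 1 point. Maple, at 2.25 equivalents, reads 3.2% at 4.00 h, far below oak's 32.6%.

*Then reckon north.* I solve the two ends. With no ligand, starting complex stays at its full charge; at oak's equivalents, it reads 32.6% at 4.00 h. Joining these gives 46.1% for north.

*But that line may bend. What then?* Continuing the line from alder through oak instead gives 39.3%, so I commit to that bracket, with starting complex leading. For complex with one exchanged I take oak's reading, 22.0%.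

The forecast names starting complex for north and complex with three exchanged for north-west, with 24% of complex with one exchanged, a little above mine. It reads the stall as “the ligand running out, or a near-balance”.

North gives starting complex at 43.5% with 19.5% of complex with one exchanged, and north-west gives complex with three exchanged at 58.2%.

    starting complex + incoming ligand → leaving ligand + complex with one exchanged (k = 0.00620 M⁻¹ s⁻¹)
    complex with one exchanged + incoming ligand → leaving ligand + complex with two exchanged (k = 0.00840 M⁻¹ s⁻¹)
    complex with two exchanged + incoming ligand → leaving ligand + complex with three exchanged (k = 0.00250 M⁻¹ s⁻¹)
    complex with one exchanged → over-reaction product (k = 3.00 × 10⁻⁵ s⁻¹)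
    complex with one exchanged ⇌ isomer of the product (K = 0.320, k = 0.00120 s⁻¹)

The forecast's leader changes in a flask like north charged with 0.050 M of starting complex: at 3.20 equivalents, complex with three exchanged leads with 66.9%. In north, the 0.800 equivalents are spent, with 0% of the incoming ligand left at 4.00 h. Starting complex in north reads 43.5% at 4.00 h and 43.5% at 40.0 h, but the flask has not come to rest. By 40.0 h, over-reaction product climbs from 9.65% to 34.1%, while complex with one exchanged falls from 19.5% to 1.03%.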